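## The problem

Compound 18 is an open-chain bis(bibenzyl). Four benzene rings A–D are joined A–B and C–D by CH2CH2 bridges and B–C by a diaryl ether oxygen. That oxygen sits on ring B ortho to a free hydroxyl and meta to the bridge, and on ring C para to the bridge. There is no stereocentre, so the task is one of placing four aryl oxygens and telling them apart. Ring A must end as a methyl ether while rings B and D end as free phenols. A final ether cleavage with boron or aluminium halides is therefore excluded, and the two phenols must travel under groups that come off without touching OMe. The ether carbon of ring B is flanked by an oxygen substituent, so the diaryl C–O bond has to be made at a hindered, electron-rich position. The free phenols, above all the catechol-type ring B, are oxidisable and should be unmasked last. Ring A carries only OMe at C3 and the bridge at C1, with four CH positions. This 1,3 pattern maps onto C4 (OMe) and C6 (methyl) of 4-methoxy-6-methyl-2-pyrone 5, whose C3 and C5 are already CH and whose 6-methyl group is acidic enough to be joined to ring B. The two missing CH carbons can then come from an acetylene equivalent while O1 and C2 of the pyrone leave.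

## Retrosynthesis

**18 from 17.** The two phenols of 18 are traced back to the bis(benzyl ether) 17. Benzyl is chosen over methyl, silyl or acetal groups because one neutral hydrogenolysis removes both and cannot touch the ring A methyl ether. The forward step must only leave the diaryl ether and the anisole alone.

**17 from 11 and 16.** The bond between the ether oxygen and C3 of ring B is cut, giving aryl bromide 11 (rings A and B) and phenol 16 (rings C and D). The neighbouring cut, between the oxygen and ring C, would need a ring B catechol with its two adjacent oxygens differentiated and an unactivated ring C halide. With the cut chosen, the oxygen and bromine pattern of ring B is bought ready-made in 1. The two halves are of similar size, so the route is convergent. The forward reaction is a copper-catalysed Ullmann-type etherification at a bromide ortho to a benzyloxy group.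

**16 from 12 and 13.** The bond between the bridge CH2 and ring D is cut, giving 4-acetoxystyrene 12 and 1-(benzyloxy)-3-bromobenzene 13, both commercial. An olefination followed by hydrogenation would also make this bridge, but hydrogenation would strip the ring D benzyl ether that must last until the end. A B-alkyl Suzuki–Miyaura coupling through borane 14 gives the saturated bridge directly. The forward sequence needs terminal hydroboration, sp3–sp2 coupling and removal of the acetate (15 to 16), all in one flask.

**11 from 7 and 8 (the strategic cut).** With ring A numbered from the bridge carbon (OMe on C3), the C4–C5 and C6–C1 bonds are cut. Carbons C5 and C6 come from phenyl vinyl sulfoxide 8 and the rest of the ring from pyrone 7. The conventional cut through the bridge would buy ring A as a 3-methoxybenzyl unit. The pyrone cut instead draws four ring carbons, the methoxy group and one bridge carbon from one cheap heterocycle, and the meta relation cannot come out wrong. Precursor 7 has one ring fewer and is one C–C bond away from 5. The forward step is a cycloaddition followed by decarboxylation and sulfoxide elimination on a diene known to be slow, so the spectator groups of 7 (aryl bromide, benzyl aryl ether, saturated bridge) are chosen to stand prolonged heating.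

**7 from 5 and 4.** The central CH2–CH2 bond of the A–B bridge is cut. Deprotonation of the 6-methyl group of 5 gives the vinylogous lithium enolate 6, which is alkylated by benzylic bromide 4. This fixes the bridge length and leaves the pyrone untouched for the key step.

**4 from 1.** Bromide 4 comes by functional-group changes from 3-bromo-4-hydroxybenzaldehyde 1: O-benzylation to 2, reduction to alcohol 3 and bromination. No skeletal bond is made, and the bromine that later becomes the ether oxygen is present from the start.

## Roads not taken

**Alternative 1:** Ring B is taken apart instead of ring A.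
- **Cut and key step.** Phenol 16 would be O-alkylated with an α-haloacetone to the aryloxyacetone A1. A1 would be combined with the α-methylene aldehyde A2 in a Michael addition and aldol condensation to give cyclohexenone A3. Dehydrogenation of A3 to phenol A4 and hydrogenolysis would complete the synthesis.
- **Merits.** The ether oxygen is attached by SN2 at an sp3 carbon before ring B exists, so no hindered aryl C–O coupling is needed. This is better than the chosen plan at its weakest ordinary step. The annulation is also regioconvergent: whichever α-carbon of A1 acts as the Michael donor, aromatisation gives the same 1,2,4-pattern.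
- **Weak points.** A2 is a polymerisation-prone enal that itself takes several steps. The unsymmetrical ketone A1 can undergo self-aldol reaction and double Michael addition. A3 is at the wrong oxidation level. Its dehydrogenation must be done with an oxidant in the presence of two bibenzyl bridges and a benzyl ether. A3 could also aromatise the wrong way by expelling the aryloxy group, since it is at the oxidation level of a simple para-substituted phenol plus 16.
- **Comparison.** The step count would be similar or higher. The chosen plan reaches the aromatic oxidation level of its new ring without any oxidant and keeps the oxygen pattern of ring B from a commercial arene.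

**Alternative 2:** No ring is built.
- **Cut and key step.** Both aryl–CH2 bonds on rings B and C are cut as aryl–alkynyl bonds. The bromo-iodo diaryl ether A5 would be coupled in one pot, first at the iodide with 3-ethynylphenol A6 at room temperature, then at the bromide with 3-ethynylanisole A7 on heating. This would give bis-alkyne A8, and one hydrogenation would reduce both alkynes and remove the benzyl group.
- **Merits.** This road is shorter than the chosen plan and uses mild, very well precedented couplings. In step economy it is better.
- **Weak points.** A5 still needs a diaryl ether synthesis of the same kind as step 7. The ring B bromide lies para to an alkoxy group and is a deactivated Sonogashira partner. Any leakage in halide selectivity, or alkyne left over from the first stage, gives constitutional isomers of A8 in which OMe and OH have changed rings. These differ from the desired compound only by the position of one methyl group and would be very hard to remove. Oxidative alkyne homocoupling in the presence of a free phenol is a further drain.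
- **Comparison.** The chosen plan sets against the shorter route that the position of the methyl ether is fixed by construction, with no selectivity between two similar halides or two similar alkynes to be maintained, and that its building blocks are cheaper.

**Alternative 3:** Ring D is built last.
- **Cut and key step.** β-Keto ester A9, carrying the complete A–B–C assembly, would undergo Michael addition to methyl vinyl ketone A10 and aldol condensation to cyclohexenone ester A11. Ester hydrolysis, decarboxylation and dehydrogenation would then give the ring D phenol.
- **Merits.** The annulation is mild and reliable, and it sets the meta relation of hydroxyl and bridge by construction, as the pyrone does for ring A. It needs no forcing temperature, which is an advantage over the chosen key step.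
- **Weak points.** The ring it builds is the simplest of the four, available for little as 13. A9 presupposes the diaryl ether and the A–B bibenzyl, so the annulation adds steps instead of replacing them and comes at the end of a long linear sequence. A11 needs three further operations, one of them an oxidation next to benzylic positions and a benzyl ether.
- **Comparison.** The chosen plan builds its ring early, on a small substrate, and reaches the arene in one operation through two traceless losses.

Key step: step 5

Assumption: the non-isolated cycloadducts 9 and 10 are drawn with the sulfinyl-bearing carbon bonded to pyrone C6, the orientation expected on electronic grounds. They would form as mixtures of diastereomers, and either orientation leads to the same arene 11.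

## Route

Step 1
Reactants: 1 3-bromo-4-hydroxybenzaldehyde
Product: 2 4-(benzyloxy)-3-bromobenzaldehyde
Conditions: BnBr, K2CO3, DMF, rt
Reagents that add atoms: benzyl bromide, BrCc1ccccc1
Why: Williamson ether synthesis; the phenoxide, acidified by the para formyl and ortho bromo groups, should be alkylated cleanly, and carbonate does not affect the aldehyde.

Step 2
Reactants: 2 4-(benzyloxy)-3-bromobenzaldehyde
Product: 3 [4-(benzyloxy)-3-bromophenyl]methanol
Conditions: NaBH4, MeOH/THF, 0 °C
Reagents that add atoms: none
Why: Borohydride reduction of an aromatic aldehyde to the benzylic alcohol; aryl bromide and benzyl ether are inert to NaBH4.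

Step 3
Reactants: 3 [4-(benzyloxy)-3-bromophenyl]methanol
Product: 4 1-(benzyloxy)-2-bromo-4-(bromomethyl)benzene
Conditions: PBr3, CH2Cl2, 0 °C
Reagents that add atoms: phosphorus tribromide, BrP(Br)Br
Why: Bromination of a benzylic alcohol through its phosphite ester with SN2 displacement by bromide; low temperature and short contact time should spare the benzyl aryl ether, and the bromide is used without storage.

Step 4
Reactants: 5 4-methoxy-6-methyl-2H-pyran-2-one; 4 1-(benzyloxy)-2-bromo-4-(bromomethyl)benzene
Product: 7 6-{2-[4-(benzyloxy)-3-bromophenyl]ethyl}-4-methoxy-2H-pyran-2-one, via lithiated pyrone 6 (not isolated)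
Conditions: LiN(iPr)2 (1.1 equiv), THF/DMPU, −78 °C; then 4, −78 to −40 °C
Reagents that add atoms: none
Why: Vinylogous enolate alkylation; the amide base removes a proton from the 6-methyl group (anion delocalised through C5, C3 and the carbonyl oxygen) and the dienolate 6 attacks the benzylic bromide by SN2 at its exocyclic carbon. A delocalised lithium dienolate does not undergo halogen–metal exchange with the aryl bromide, and a slight excess of 5 with slow addition of 4 limits double alkylation.

Step 5
Reactants: 7 6-{2-[4-(benzyloxy)-3-bromophenyl]ethyl}-4-methoxy-2H-pyran-2-one; 8 phenyl vinyl sulfoxide (racemic)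
Product: 11 1-(benzyloxy)-2-bromo-4-[2-(3-methoxyphenyl)ethyl]benzene, via bridged bicyclic lactone 9 (not isolated), via sulfinyl cyclohexadiene 10 (not isolated)
Conditions: 8 (5 equiv), BHT (cat.), 1,2-dichlorobenzene (about 1 M in 7), 150 °C, sealed tube
Reagents that add atoms: none
Why: Thermal Diels–Alder benzannulation of a 2-pyrone with an acetylene equivalent: the diene C3=C4–C5=C6 of 7 adds the vinyl group of 8 across C3 and C6 to give bridged lactone 9, cycloreversion expels CO2 to give cyclohexa-1,3-diene 10, and thermal syn-elimination of benzenesulfenic acid from 10 gives arene 11. The closest known reaction type is the pyrone Diels–Alder and decarboxylation sequence with alkynes and with vinyl sulfoxides or other masked acetylenes. Ring A is closed by an intermolecular [4+2] cycloaddition that forms the C3–CH2 and C6–CH(S) bonds in one event, and it becomes a benzene ring through the two eliminations, both irreversible, which pull a sluggish cycloaddition forward. The stereocentres of 9 and 10 (bridgeheads, sulfinyl carbon, sulfur) are all destroyed, so endo/exo and facial selectivity do not matter and the racemic sulfoxide suffices. Only site selectivity is needed: the pyrone can react only across C3 and C6, and the meta relation of OMe (C4) and chain (C6) is fixed within 7 whichever way the sulfoxide adds (electron donation from O1 and the 4-methoxy group towards C3 should favour bonding of the CH2 terminus to C3, as drawn for 9). The 4-methoxy group makes the pyrone a slow diene, hence the excess of 8, the high concentration and 150 °C, which the aryl bromide, benzyl aryl ether and saturated bridge should tolerate. The sulfenic acid is consumed by self-condensation or by the excess of 8, and BHT suppresses radical polymerisation of the dienophile.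

Step 6
Reactants: 12 4-ethenylphenyl acetate (4-acetoxystyrene); 13 1-(benzyloxy)-3-bromobenzene
Product: 16 4-{2-[3-(benzyloxy)phenyl]ethyl}phenol, via B-alkyl borane 14 (not isolated), via bibenzyl acetate 15 (not isolated)
Conditions: 9-BBN, THF, 0 °C to rt; then 13, PdCl2(dppf) (3 mol%), K3PO4, DMF, 50 °C; then NaOH aq, MeOH, rt; 1 M HCl work-up
Reagents that add atoms: none
Why: Anti-Markovnikov hydroboration of the styrene with 9-BBN followed by B-alkyl Suzuki–Miyaura coupling with aryl bromide 13; the wide-bite-angle ligand of PdCl2(dppf) disfavours β-hydride elimination. Saponification of the aryl acetate in the same flask gives the phenol, and any acetate lost earlier converges on 16; the ring D benzyl ether never meets hydrogenation conditions.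

Step 7
Reactants: 11 1-(benzyloxy)-2-bromo-4-[2-(3-methoxyphenyl)ethyl]benzene; 16 4-{2-[3-(benzyloxy)phenyl]ethyl}phenol
Product: 17 1-(benzyloxy)-2-(4-{2-[3-(benzyloxy)phenyl]ethyl}phenoxy)-4-[2-(3-methoxyphenyl)ethyl]benzene
Conditions: CuI (20 mol%), N,N-dimethylglycine hydrochloride (60 mol%), Cs2CO3, 1,4-dioxane, 100 °C
Reagents that add atoms: none
Why: Ullmann-type diaryl ether synthesis under copper catalysis with an amino acid ligand; the caesium phenoxide of 16 couples with aryl bromide 11. Each partner has a single reactive site, and the ortho benzyloxy group slows the coupling but can assist by coordinating copper.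

Step 8
Reactants: 17 1-(benzyloxy)-2-(4-{2-[3-(benzyloxy)phenyl]ethyl}phenoxy)-4-[2-(3-methoxyphenyl)ethyl]benzene
Product: 18 2-{4-[2-(3-hydroxyphenyl)ethyl]phenoxy}-4-[2-(3-methoxyphenyl)ethyl]phenol (the target)
Conditions: H2 (1 atm), Pd/C, EtOAc/MeOH, rt
Reagents that add atoms: none
Why: Hydrogenolysis of both benzyl aryl ethers over Pd/C; the aryl methyl ether, the diaryl ether and the saturated bridges are stable under these conditions, and no stereocentre is involved.

## Compound list

1 | 3-bromo-4-hydroxybenzaldehyde | O=Cc1ccc(O)c(Br)c1 | starting material
2 | 4-(benzyloxy)-3-bromobenzaldehyde | O=Cc1ccc(OCc2ccccc2)c(Br)c1 | intermediate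
3 | [4-(benzyloxy)-3-bromophenyl]methanol | OCc1ccc(OCc2ccccc2)c(Br)c1 | intermediate
4 | 1-(benzyloxy)-2-bromo-4-(bromomethyl)benzene | BrCc1ccc(OCc2ccccc2)c(Br)c1 | intermediate
5 | 4-methoxy-6-methyl-2H-pyran-2-one | COC1=CC(=O)OC(C)=C1 | starting material
6 | (4-methoxy-2-oxo-2H-pyran-6-yl)methyllithium (lithium dienolate of 5) | [Li]CC1=CC(OC)=CC(=O)O1 | intermediate (not isolated)
7 | 6-{2-[4-(benzyloxy)-3-bromophenyl]ethyl}-4-methoxy-2H-pyran-2-one | COC1=CC(=O)OC(CCc2ccc(OCc3ccccc3)c(Br)c2)=C1 | intermediate
8 | phenyl vinyl sulfoxide (racemic) | C=CS(=O)c1ccccc1 | starting material
9 | 1-{2-[4-(benzyloxy)-3-bromophenyl]ethyl}-8-methoxy-6-(phenylsulfinyl)-2-oxabicyclo[2.2.2]oct-7-en-3-one (mixture of diastereomers) | O=C1OC2(CCc3ccc(OCc4ccccc4)c(Br)c3)C(S(=O)c3ccccc3)CC1C(OC)=C2 | intermediate (not isolated)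
10 | 1-(benzyloxy)-2-bromo-4-{2-[3-methoxy-6-(phenylsulfinyl)cyclohexa-1,3-dien-1-yl]ethyl}benzene (mixture of diastereomers) | COC1=CCC(S(=O)c2ccccc2)C(CCc2ccc(OCc3ccccc3)c(Br)c2)=C1 | intermediate (not isolated)
11 | 1-(benzyloxy)-2-bromo-4-[2-(3-methoxyphenyl)ethyl]benzene | COc1cccc(CCc2ccc(OCc3ccccc3)c(Br)c2)c1 | intermediate
12 | 4-ethenylphenyl acetate (4-acetoxystyrene) | CC(=O)Oc1ccc(C=C)cc1 | starting material
13 | 1-(benzyloxy)-3-bromobenzene | Brc1cccc(OCc2ccccc2)c1 | starting material
14 | 4-[2-(9-borabicyclo[3.3.1]nonan-9-yl)ethyl]phenyl acetate | CC(=O)Oc1ccc(CCB2C3CCCC2CCC3)cc1 | intermediate (not isolated)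
15 | 4-{2-[3-(benzyloxy)phenyl]ethyl}phenyl acetate | CC(=O)Oc1ccc(CCc2cccc(OCc3ccccc3)c2)cc1 | intermediate (not isolated)
16 | 4-{2-[3-(benzyloxy)phenyl]ethyl}phenol | Oc1ccc(CCc2cccc(OCc3ccccc3)c2)cc1 | intermediate
17 | 1-(benzyloxy)-2-(4-{2-[3-(benzyloxy)phenyl]ethyl}phenoxy)-4-[2-(3-methoxyphenyl)ethyl]benzene | COc1cccc(CCc2ccc(OCc3ccccc3)c(Oc3ccc(CCc4cccc(OCc5ccccc5)c4)cc3)c2)c1 | intermediate
18 | 2-{4-[2-(3-hydroxyphenyl)ethyl]phenoxy}-4-[2-(3-methoxyphenyl)ethyl]phenol | COc1cccc(CCc2ccc(O)c(Oc3ccc(CCc4cccc(O)c4)cc3)c2)c1 | target

## Step count and risks

Total step count: 8. Longest linear sequence: 7 steps (steps 1, 2, 3, 4, 5, 7 and 8); step 6 is a one-step side branch.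

**Step 5 (key step).** The cycloaddition may be too slow to outrun thermal degradation of the dienophile, or the electrophilic sulfur by-products may sulfenylate the nucleophilic C3 of unreacted pyrone, because the 4-methoxy group makes the pyrone a poor diene. The fallback gives up building ring A and buys it. It sets out from aldehyde 2: Horner–Wadsworth–Emmons olefination with diethyl (3-methoxybenzyl)phosphonate (NaH, THF) would give 1-(benzyloxy)-2-bromo-4-[(E)-2-(3-methoxyphenyl)ethenyl]benzene F1. Reduction of its double bond with diimide (TsNHNH2, NaOAc, DME/H2O, reflux), which leaves aryl bromide and benzyl ether alone, returns to the route at 11.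

**Step 4.** Deprotonation may occur in part at C3 of the pyrone instead of the methyl group, and the product may be deprotonated and alkylated a second time, because the acidities are close and the monoalkylated pyrone is still a vinylogous ester. The fallback replaces alkylation by condensation and reduction. It sets out from 5 and aldehyde 2: Mg(OMe)2-mediated vinylogous aldol condensation in MeOH at reflux would give 6-{(E)-2-[4-(benzyloxy)-3-bromophenyl]ethenyl}-4-methoxy-2H-pyran-2-one F2. Diimide reduction of its exocyclic disubstituted double bond (the push–pull ring double bonds should not react) returns to the route at 7.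

**Step 7.** Oxidative addition of copper to the hindered, electron-rich bromide may be slow, so that protodebromination of 11 or stalling competes. The fallback reverses the polarity of ring B. It sets out from 11: bromine–lithium exchange (n-BuLi, THF, −78 °C), trapping with B(OiPr)3 and acidic hydrolysis would give {2-(benzyloxy)-5-[2-(3-methoxyphenyl)ethyl]phenyl}boronic acid F3. Chan–Lam coupling of F3 with phenol 16 (Cu(OAc)2, pyridine, 4 Å molecular sieves, CH2Cl2, air, rt) returns to the route at 17.

**Step 6.** The alkylborane may be lost by protodeboronation or β-hydride elimination before transmetalation, or the borane may partly reduce the aryl acetate. The fallback makes the bridge by olefin arylation. It sets out from 12 and 13: Mizoroki–Heck reaction (Pd(OAc)2, P(o-tol)3, Et3N, DMF, 100 °C) would give 4-{(E)-2-[3-(benzyloxy)phenyl]ethenyl}phenyl acetate F4. Diimide reduction of the stilbene double bond, which keeps the benzyl ether, returns to the route at 15, which is saponified to 16 as in step 6.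

## Further compounds

F1 | step 5 | 1-(benzyloxy)-2-bromo-4-[(E)-2-(3-methoxyphenyl)ethenyl]benzene | COc1cccc(/C=C/c2ccc(OCc3ccccc3)c(Br)c2)c1
F2 | step 4 | 6-{(E)-2-[4-(benzyloxy)-3-bromophenyl]ethenyl}-4-methoxy-2H-pyran-2-one | COC1=CC(=O)OC(/C=C/c2ccc(OCc3ccccc3)c(Br)c2)=C1
F3 | step 7 | {2-(benzyloxy)-5-[2-(3-methoxyphenyl)ethyl]phenyl}boronic acid | COc1cccc(CCc2ccc(OCc3ccccc3)c(B(O)O)c2)c1
F4 | step 6 | 4-{(E)-2-[3-(benzyloxy)phenyl]ethenyl}phenyl acetate | CC(=O)Oc1ccc(/C=C/c2cccc(OCc3ccccc3)c2)cc1
A1 | alternative 1 | 1-(4-{2-[3-(benzyloxy)phenyl]ethyl}phenoxy)propan-2-one | CC(=O)COc1ccc(CCc2cccc(OCc3ccccc3)c2)cc1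
A2 | alternative 1 | 4-(3-methoxyphenyl)-2-methylidenebutanal | C=C(C=O)CCc1cccc(OC)c1
A3 | alternative 1 | 6-(4-{2-[3-(benzyloxy)phenyl]ethyl}phenoxy)-4-[2-(3-methoxyphenyl)ethyl]cyclohex-2-en-1-one (racemic, mixture of diastereomers) | O=C1C=CC(CCc2cccc(OC)c2)CC1Oc1ccc(CCc2cccc(OCc3ccccc3)c2)cc1
A4 | alternative 1 | 2-(4-{2-[3-(benzyloxy)phenyl]ethyl}phenoxy)-4-[2-(3-methoxyphenyl)ethyl]phenol | COc1cccc(CCc2ccc(O)c(Oc3ccc(CCc4cccc(OCc5ccccc5)c4)cc3)c2)c1
A5 | alternative 2 | 1-(benzyloxy)-4-bromo-2-(4-iodophenoxy)benzene | Brc1ccc(OCc2ccccc2)c(Oc2ccc(I)cc2)c1
A6 | alternative 2 | 3-ethynylphenol | Oc1cccc(C#C)c1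
A7 | alternative 2 | 1-ethynyl-3-methoxybenzene (3-ethynylanisole) | COc1cccc(C#C)c1
A8 | alternative 2 | 3-[(4-{2-(benzyloxy)-5-[(3-methoxyphenyl)ethynyl]phenoxy}phenyl)ethynyl]phenol | COc1cccc(C#Cc2ccc(OCc3ccccc3)c(Oc3ccc(C#Cc4cccc(O)c4)cc3)c2)c1
A9 | alternative 3 | ethyl 5-(4-{2-(benzyloxy)-5-[2-(3-methoxyphenyl)ethyl]phenoxy}phenyl)-3-oxopentanoate | CCOC(=O)CC(=O)CCc1ccc(Oc2cc(CCc3cccc(OC)c3)ccc2OCc2ccccc2)cc1
A10 | alternative 3 | but-3-en-2-one (methyl vinyl ketone) | CC(=O)C=C
A11 | alternative 3 | ethyl 2-[2-(4-{2-(benzyloxy)-5-[2-(3-methoxyphenyl)ethyl]phenoxy}phenyl)ethyl]-4-oxocyclohex-2-ene-1-carboxylate (racemic) | CCOC(=O)C1CCC(=O)C=C1CCc1ccc(Oc2cc(CCc3cccc(OC)c3)ccc2OCc2ccccc2)cc1
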